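**Retrosynthetic overview**
1. Target 17 ⇐ hydrogenolysis of the three benzyl ethers of 16 ⇐ axial-hydride reduction of the cis-2,6-disubstituted oxan-4-one 15 (sets C4).
2. 15 ⇐ 6-endo oxa-Michael closure of δ-hydroxy enone 14; this is the only ring formed, and C2 is set cis to C6.
3. 14 ⇐ enone 13 ⇐ key C–C bond (ring C2–C3): intermolecular aldol of the enolate of methyl ketone 9 with aryl aldehyde 2, then dehydration.
4. 9 ⇐ Wacker oxidation of the TBS ether of homoallylic alcohol 7 ⇐ Brown asymmetric allylation of aldehyde 5 (sets C6, the controlling stereocentre).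
5. 2 ⇐ 5-hydroxyvanillin 1; 5 ⇐ 3-(4-hydroxyphenyl)propan-1-ol 3 (benzylation, oxidation).

Assumption: the SMILES is read as the all-cis (2S,4R,6S)-oxan-4-ol; 1, 3 and (+)-Ipc2BOMe (the (−)-α-pinene series) are bought.

**Step 1**
Reactants: 1 3,4-dihydroxy-5-methoxybenzaldehyde (5-hydroxyvanillin)
Product: 2 3,4-bis(benzyloxy)-5-methoxybenzaldehyde
Conditions: BnBr (2.4 equiv), K2CO3, cat. KI, DMF, 60 °C
Reagents that add atoms: benzyl bromide, BrCc1ccccc1
Why: Williamson ether synthesis; both phenoxides are alkylated cleanly and the aldehyde is inert to carbonate.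

**Step 2**
Reactants: 3 3-(4-hydroxyphenyl)propan-1-ol
Product: 4 3-[4-(benzyloxy)phenyl]propan-1-ol
Conditions: BnBr (1.05 equiv), K2CO3, acetone, reflux
Reagents that add atoms: benzyl bromide, BrCc1ccccc1
Why: Williamson ether synthesis; K2CO3 deprotonates only the phenol, so the primary alcohol is left free.

**Step 3**
Reactants: 4 3-[4-(benzyloxy)phenyl]propan-1-ol
Product: 5 3-[4-(benzyloxy)phenyl]propanal
Conditions: TEMPO (10 mol%), PhI(OAc)2 (1.1 equiv), CH2Cl2, rt
Reagents that add atoms: none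
Why: TEMPO/oxoammonium oxidation stops at the aldehyde and does not touch the benzyl aryl ether.

**Step 4**
Reactants: 5 3-[4-(benzyloxy)phenyl]propanal
Product: 7 (S)-1-[4-(benzyloxy)phenyl]hex-5-en-3-ol, via borinate ester 6 (not isolated)
Conditions: (+)-Ipc2BOMe (1.3 equiv), allylMgBr (1.2 equiv), Et2O, −78 °C → rt; then 5, −78 °C; then 3 M NaOH, 30% H2O2
Reagents that add atoms: allylmagnesium bromide, C=CC[Mg]Br
Why: Brown asymmetric carbonyl allylation; the allylborane carrying (1S,2S,3S,5R)-isopinocampheyl groups transfers allyl to the Re face of the unbranched aldehyde through a chair transition state, giving the (S)-carbinol (typically 90–95% ee).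

**Step 5**
Reactants: 7 (S)-1-[4-(benzyloxy)phenyl]hex-5-en-3-ol
Product: 8 (S)-{[1-(4-(benzyloxy)phenyl)hex-5-en-3-yl]oxy}(tert-butyl)dimethylsilane
Conditions: TBSCl (1.3 equiv), imidazole (2.5 equiv), DMF, rt
Reagents that add atoms: tert-butyldimethylsilyl chloride, CC(C)(C)[Si](C)(C)Cl
Why: standard silylation of a secondary alcohol; it blocks the hydroxyl for the Wacker and enolate steps without touching the stereocentre.

**Step 6**
Reactants: 8 (S)-{[1-(4-(benzyloxy)phenyl)hex-5-en-3-yl]oxy}(tert-butyl)dimethylsilane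
Product: 9 (S)-6-[4-(benzyloxy)phenyl]-4-[(tert-butyldimethylsilyl)oxy]hexan-2-one
Conditions: PdCl2 (10 mol%), CuCl (1 equiv), O2 (1 atm), DMF/H2O 7:1, rt
Reagents that add atoms: water, O
Why: Tsuji–Wacker oxidation gives Markovnikov hydroxypalladation of the terminal alkene and hence the methyl ketone; benzyl and silyl ethers survive.

**Step 7**
Reactants: 9 (S)-6-[4-(benzyloxy)phenyl]-4-[(tert-butyldimethylsilyl)oxy]hexan-2-one; 2 3,4-bis(benzyloxy)-5-methoxybenzaldehyde
Product: 11 (5S)-1-[3,4-bis(benzyloxy)-5-methoxyphenyl]-7-[4-(benzyloxy)phenyl]-5-[(tert-butyldimethylsilyl)oxy]-1-hydroxyheptan-3-one (about 1:1 mixture of C1 epimers), via lithium enolate 10 (not isolated)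
Conditions: LDA (1.1 equiv), THF, −78 °C; then 2, −78 °C; sat. NH4Cl
Reagents that add atoms: none
Why: directed intermolecular aldol addition; kinetic deprotonation occurs at the methyl group, so the silyloxy group cannot be eliminated, and the aldehyde cannot enolise. The new carbinol centre is removed in step 8, so its configuration does not matter.

**Step 8**
Reactants: 11 (5S)-β-hydroxy ketone (epimer mixture)
Product: 13 (1E,5S)-1-[3,4-bis(benzyloxy)-5-methoxyphenyl]-7-[4-(benzyloxy)phenyl]-5-[(tert-butyldimethylsilyl)oxy]hept-1-en-3-one, via mesylate 12 (not isolated)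
Conditions: MsCl (1.5 equiv), Et3N (4 equiv), CH2Cl2, 0 °C → rt
Reagents that add atoms: none
Why: mesylation followed by E1cB elimination converts both epimers into the conjugated (E)-aryl enone; the silyloxy group is a much poorer leaving group and stays.

**Step 9**
Reactants: 13 (1E,5S)-silyloxy enone
Product: 14 (1E,5S)-1-[3,4-bis(benzyloxy)-5-methoxyphenyl]-7-[4-(benzyloxy)phenyl]-5-hydroxyhept-1-en-3-one
Conditions: HF·pyridine, pyridine, THF, 0 °C → rt
Reagents that add atoms: none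
Why: buffered acidic fluoride desilylation frees the alcohol without the retro-aldol or elimination that basic fluoride can cause; any 15 already formed is carried forward.

**Step 10**
Reactants: 14 (1E,5S)-δ-hydroxy enone
Product: 15 (2S,6S)-2-[3,4-bis(benzyloxy)-5-methoxyphenyl]-6-{2-[4-(benzyloxy)phenyl]ethyl}oxan-4-one
Conditions: Amberlyst-15, CH2Cl2, rt
Reagents that add atoms: none
Why: acid-catalysed 6-endo-trig intramolecular oxa-Michael addition is reversible and settles on the chair with the C2 aryl and C6 alkyl groups both equatorial, so C2 is set cis to C6 (2S).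

**Step 11**
Reactants: 15 (2S,6S)-oxan-4-one
Product: 16 (2S,4R,6S)-2-[3,4-bis(benzyloxy)-5-methoxyphenyl]-6-{2-[4-(benzyloxy)phenyl]ethyl}oxan-4-ol
Conditions: NaBH4, MeOH/CH2Cl2, −20 °C
Reagents that add atoms: none
Why: the small hydride attacks the chair ketone axially and gives the equatorial (4R) alcohol, all-cis (typically ≥9:1); the axial epimer is removed by chromatography.

**Step 12**
Reactants: 16 (2S,4R,6S)-tribenzyl ether
Product: 17 5-{(2S,4R,6S)-4-hydroxy-6-[2-(4-hydroxyphenyl)ethyl]oxan-2-yl}-3-methoxybenzene-1,2-diol (target)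
Conditions: H2 (1 atm), 10% Pd/C, EtOAc/MeOH 4:1, rt, stopped at full conversion
Reagents that add atoms: none
Why: catalytic hydrogenolysis cleaves the three O-benzyl aryl ethers much faster than the cyclic benzylic C–O bond; no stereocentre is touched.

**Compound list**
1 | 3,4-dihydroxy-5-methoxybenzaldehyde (5-hydroxyvanillin) | COc1cc(C=O)cc(O)c1O | starting material
2 | 3,4-bis(benzyloxy)-5-methoxybenzaldehyde | COc1cc(C=O)cc(OCc2ccccc2)c1OCc1ccccc1 | intermediate
3 | 3-(4-hydroxyphenyl)propan-1-ol | OCCCc1ccc(O)cc1 | starting material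
4 | 3-[4-(benzyloxy)phenyl]propan-1-ol | OCCCc1ccc(OCc2ccccc2)cc1 | intermediate
5 | 3-[4-(benzyloxy)phenyl]propanal | O=CCCc1ccc(OCc2ccccc2)cc1 | intermediate
6 | (S)-1-[4-(benzyloxy)phenyl]hex-5-en-3-yl diisopinocampheylborinate | C=CC[C@H](CCc1ccc(OCc2ccccc2)cc1)OB([C@H]1C[C@H]2C[C@@H]([C@@H]1C)C2(C)C)[C@H]1C[C@H]2C[C@@H]([C@@H]1C)C2(C)C | intermediate (not isolated)
7 | (S)-1-[4-(benzyloxy)phenyl]hex-5-en-3-ol | C=CC[C@H](CCc1ccc(OCc2ccccc2)cc1)O | intermediate
8 | (S)-{[1-(4-(benzyloxy)phenyl)hex-5-en-3-yl]oxy}(tert-butyl)dimethylsilane | C=CC[C@H](CCc1ccc(OCc2ccccc2)cc1)O[Si](C)(C)C(C)(C)C | intermediate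
9 | (S)-6-[4-(benzyloxy)phenyl]-4-[(tert-butyldimethylsilyl)oxy]hexan-2-one | CC(=O)C[C@H](CCc1ccc(OCc2ccccc2)cc1)O[Si](C)(C)C(C)(C)C | intermediate
10 | lithium (S)-6-[4-(benzyloxy)phenyl]-4-[(tert-butyldimethylsilyl)oxy]hex-1-en-2-olate | [Li]OC(=C)C[C@H](CCc1ccc(OCc2ccccc2)cc1)O[Si](C)(C)C(C)(C)C | intermediate (not isolated)
11 | (5S)-1-[3,4-bis(benzyloxy)-5-methoxyphenyl]-7-[4-(benzyloxy)phenyl]-5-[(tert-butyldimethylsilyl)oxy]-1-hydroxyheptan-3-one (C1 epimer mixture) | COc1cc(C(O)CC(=O)C[C@H](CCc2ccc(OCc3ccccc3)cc2)O[Si](C)(C)C(C)(C)C)cc(OCc2ccccc2)c1OCc1ccccc1 | intermediate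
12 | (5S)-1-[3,4-bis(benzyloxy)-5-methoxyphenyl]-7-[4-(benzyloxy)phenyl]-5-[(tert-butyldimethylsilyl)oxy]-3-oxoheptyl methanesulfonate (C1 epimer mixture) | COc1cc(C(CC(=O)C[C@H](CCc2ccc(OCc3ccccc3)cc2)O[Si](C)(C)C(C)(C)C)OS(C)(=O)=O)cc(OCc2ccccc2)c1OCc1ccccc1 | intermediate (not isolated)
13 | (1E,5S)-1-[3,4-bis(benzyloxy)-5-methoxyphenyl]-7-[4-(benzyloxy)phenyl]-5-[(tert-butyldimethylsilyl)oxy]hept-1-en-3-one | COc1cc(/C=C/C(=O)C[C@H](CCc2ccc(OCc3ccccc3)cc2)O[Si](C)(C)C(C)(C)C)cc(OCc2ccccc2)c1OCc1ccccc1 | intermediate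
14 | (1E,5S)-1-[3,4-bis(benzyloxy)-5-methoxyphenyl]-7-[4-(benzyloxy)phenyl]-5-hydroxyhept-1-en-3-one | COc1cc(/C=C/C(=O)C[C@H](CCc2ccc(OCc3ccccc3)cc2)O)cc(OCc2ccccc2)c1OCc1ccccc1 | intermediate
15 | (2S,6S)-2-[3,4-bis(benzyloxy)-5-methoxyphenyl]-6-{2-[4-(benzyloxy)phenyl]ethyl}oxan-4-one | COc1cc([C@@H]2CC(=O)C[C@H](CCc3ccc(OCc4ccccc4)cc3)O2)cc(OCc2ccccc2)c1OCc1ccccc1 | intermediate
16 | (2S,4R,6S)-2-[3,4-bis(benzyloxy)-5-methoxyphenyl]-6-{2-[4-(benzyloxy)phenyl]ethyl}oxan-4-ol | COc1cc([C@@H]2C[C@H](O)C[C@H](CCc3ccc(OCc4ccccc4)cc3)O2)cc(OCc2ccccc2)c1OCc1ccccc1 | intermediate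
17 | 5-{(2S,4R,6S)-4-hydroxy-6-[2-(4-hydroxyphenyl)ethyl]oxan-2-yl}-3-methoxybenzene-1,2-diol | COc1cc([C@@H]2C[C@H](O)C[C@H](CCc3ccc(O)cc3)O2)cc(O)c1O | target

**Totals**
Total step count: 12. Longest linear sequence: 11 steps (3 → 17, steps 2–12); step 1 is the side branch.

**Steps most likely to fail**

Step 4. The allylation may give less than the needed ee, and every later stereocentre is relayed from this one. The fallback sets out from aldehyde 5 and comes back at 7. Corey–Chaykovsky methylenation (Me3S+ I−, NaH, DMSO/THF) gives racemic 2-{2-[4-(benzyloxy)phenyl]ethyl}oxirane F1. Jacobsen hydrolytic kinetic resolution with the (salen)Co(III)OAc enantiomer that hydrolyses the (R)-epoxide (expected to be the (S,S)-catalyst; 0.55 equiv H2O) leaves (S)-2-{2-[4-(benzyloxy)phenyl]ethyl}oxirane F2 in >99% ee. Copper-catalysed opening at the CH2 terminus with vinylmagnesium bromide (cat. CuI, THF, −30 °C) then gives 7.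

Step 10. The oxa-Michael closure may compete with dehydration to the dienone or stall short of full cis selectivity. The fallback sets out from homoallylic alcohol 7 together with aldehyde 2 and comes back at 16. A Prins cyclisation (TFA, CH2Cl2, 0 °C → rt) through the chair oxocarbenium ion, with all substituents equatorial, gives (2S,4R,6S)-2-[3,4-bis(benzyloxy)-5-methoxyphenyl]-6-{2-[4-(benzyloxy)phenyl]ethyl}oxan-4-yl trifluoroacetate F3. Methanolysis (K2CO3, MeOH, rt) gives 16 directly, bypassing 8–15.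

Step 12. Hydrogenolysis may also cleave the ring benzylic C2–O bond of the electron-rich aryl ether, or the catechol may oxidise during handling. The fallback sets out from 16 and comes back at 17. It replaces reduction by Lewis-acid debenzylation with a cation scavenger (BCl3, pentamethylbenzene, CH2Cl2, −78 °C, then MeOH quench), which leaves the methyl ether and the ring in place. No new compound is made on this path (F0).

**Further compounds**
F1 | step 4 | rac-2-{2-[4-(benzyloxy)phenyl]ethyl}oxirane | C1OC1CCc1ccc(OCc2ccccc2)cc1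
F2 | step 4 | (S)-2-{2-[4-(benzyloxy)phenyl]ethyl}oxirane | C1[C@H](CCc2ccc(OCc3ccccc3)cc2)O1
F3 | step 10 | (2S,4R,6S)-2-[3,4-bis(benzyloxy)-5-methoxyphenyl]-6-{2-[4-(benzyloxy)phenyl]ethyl}oxan-4-yl trifluoroacetate | COc1cc([C@@H]2C[C@H](OC(=O)C(F)(F)F)C[C@H](CCc3ccc(OCc4ccccc4)cc3)O2)cc(OCc2ccccc2)c1OCc1ccccc1
F0 | step 12 | none | none
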